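**Retrosynthetic overview**
1. Feature used: the seven-membered lactone (O–C20–C12=C11–C10–C9–C8) bridges C8 and C12 of the 14-membered carbocycle. The C7–OAc and C8–O bonds are anti across what would be an E-C7=C8 alkene, which is the imprint of a 7,8-epoxide opened at C8 by the C20 carboxyl group.
2. Key disconnection: C7–O and C8–O(lactone) lead back to an achiral, monocyclic (1E,3E,7E,11Z)-cembratetraene 18-methyl 20-tert-butyl diester. One operation (catalyst-controlled epoxidation, then transannular 7-exo opening by the tert-butyl ester) sets both stereocentres, makes the hindered tertiary ester bond without acylating a tertiary alcohol, and closes the lactone.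
3. Carbocycle: intramolecular HWE reaction at C3=C4. The halves C4–C11 and C12–C3 are joined before that by a Z-selective HWE reaction at C11=C12.
4. Alkene geometries come from templates: E-C7=C8 from 2,3-dihydrofuran (C–O replaced by C–CH3 with retention), and C1=C2 from syn carbocupration of an ynoate.
5. Order of rings: 14-membered carbocycle (step 13), then seven-membered lactone (step 14).

Key step: step 14

Remark: cembrane numbering is used (C1 bears isopropyl, C4 bears C18O2Me, C7 bears OAc, C8 bears C19H3 and the lactone oxygen, C12 bears the lactone carbonyl C20). The target is (7R,8S). The C11=C12 bond carries no descriptor in the SMILES and is taken as cis within the seven-membered ring (Z), the only geometry this ring allows.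

**Route**

Step 1
Reactants: 1 2,3-dihydrofuran; 2 2-(2-bromoethyl)-1,3-dioxolane
Product: 4 5-[2-(1,3-dioxolan-2-yl)ethyl]-2,3-dihydrofuran, via 5-lithio-2,3-dihydrofuran 3 (not isolated)
Conditions: t-BuLi, THF, −78 to 0 °C; then 2, DMPU, −78 °C to rt
Reagents that add atoms: none
Why: The vinylic C–H next to the ring oxygen is the most acidic site, so t-BuLi gives the α-alkoxy alkenyllithium, which the primary bromide alkylates in an SN2 reaction (α-lithiation and alkylation of a cyclic enol ether); no stereocentre is formed.

Step 2
Reactants: 4 5-[2-(1,3-dioxolan-2-yl)ethyl]-2,3-dihydrofuran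
Product: 5 (E)-6-(1,3-dioxolan-2-yl)-4-methylhex-3-en-1-ol
Conditions: MeMgBr, NiCl2(PPh3)2 (5 mol %), toluene, 80 °C; then H2O
Reagents that add atoms: methylmagnesium bromide, C[Mg]Br
Why: Nickel-catalysed Kumada-type cross-coupling of the enol ether C–O bond goes with retention at the alkene carbon, so methyl (C19) takes the place of the ring oxygen, cis to the CH2CH2O arm, and the ring geometry becomes the E-C7=C8 alkene.

Step 3
Reactants: 5 (E)-6-(1,3-dioxolan-2-yl)-4-methylhex-3-en-1-ol
Product: 6 2-[(E)-6-iodo-3-methylhex-3-en-1-yl]-1,3-dioxolane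
Conditions: I2, PPh3, imidazole, CH2Cl2, 0 °C
Reagents that add atoms: iodine, II
Why: Appel-type iodination of the primary alcohol under imidazole-buffered conditions that leave the acetal and the alkene untouched.

Step 4
Reactants: 6 2-[(E)-6-iodo-3-methylhex-3-en-1-yl]-1,3-dioxolane; 7 trimethyl phosphonoacetate
Product: 9 methyl (E)-2-(dimethoxyphosphoryl)-8-(1,3-dioxolan-2-yl)-6-methyloct-5-enoate, via sodium trimethyl phosphonoacetate carbanion 8 (not isolated)
Conditions: NaH, DMF, 0 °C; then 6, 50 °C (7 in excess)
Reagents that add atoms: none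
Why: SN2 alkylation of the stabilised phosphonoacetate carbanion, used in excess to suppress double alkylation; the new centre C4 is racemic and is erased in step 13.

Step 5
Reactants: 9 methyl (E)-2-(dimethoxyphosphoryl)-8-(1,3-dioxolan-2-yl)-6-methyloct-5-enoate
Product: 10 methyl (E)-2-(dimethoxyphosphoryl)-6-methyl-9-oxonon-5-enoate
Conditions: 1 M aq. HCl, THF, rt
Reagents that add atoms: water, O
Why: Acid-catalysed hydrolysis of the dioxolane; the phosphonoacetate and the unconjugated trisubstituted alkene are inert to dilute acid at room temperature.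

Step 6
Reactants: 11 4-bromobut-1-yne
Product: 13 methyl 5-bromopent-2-ynoate, via lithium 4-bromobut-1-ynide 12 (not isolated)
Conditions: n-BuLi (1.0 equiv), THF, −78 °C; then ClCO2Me, −78 to 0 °C
Reagents that add atoms: methyl chloroformate, COC(=O)Cl
Why: At −78 °C deprotonation of the terminal alkyne is faster than any attack on the primary bromide, and the chloroformate acylates the acetylide (acetylide acylation), which installs C3.

Step 7
Reactants: 13 methyl 5-bromopent-2-ynoate
Product: 15 methyl (E)-3-(2-bromoethyl)-4-methylpent-2-enoate, via alkenylcopper adduct 14 (not isolated)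
Conditions: i-PrMgCl, CuI, THF, −40 to −78 °C; then 13, −78 °C; aq. NH4Cl at −78 °C
Reagents that add atoms: isopropylmagnesium chloride, CC(C)[Mg]Cl
Why: Syn carbocupration (conjugate addition) of the organocopper reagent to the ynoate puts isopropyl and copper on the same side, and protonation of the alkenylcopper at −78 °C, where it is configurationally stable, leaves C3 cis to C14 and fixes the C1=C2 geometry; the primary bromide is too slow to react at this temperature.

Step 8
Reactants: 15 methyl (E)-3-(2-bromoethyl)-4-methylpent-2-enoate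
Product: 16 (E)-3-(2-bromoethyl)-4-methylpent-2-en-1-ol
Conditions: DIBAL-H (2.2 equiv), CH2Cl2, −78 °C; then H2O
Reagents that add atoms: none
Why: DIBAL-H reduces the conjugated ester in 1,2-fashion to the allylic alcohol without touching the alkyl bromide or the alkene geometry.

Step 9
Reactants: 17 diphenyl phosphite; 18 tert-butyl bromoacetate
Product: 19 tert-butyl 2-(diphenoxyphosphoryl)acetate
Conditions: Et3N, CH2Cl2, 0 °C to rt
Reagents that add atoms: none
Why: Michaelis–Becker reaction, in which the phosphite deprotonated by the amine displaces bromide from the α-bromo ester through phosphorus.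

Step 10
Reactants: 19 tert-butyl 2-(diphenoxyphosphoryl)acetate; 16 (E)-3-(2-bromoethyl)-4-methylpent-2-en-1-ol
Product: 21 tert-butyl (E)-2-(diphenoxyphosphoryl)-7-hydroxy-5-isopropylhept-5-enoate, via sodium diphenylphosphonoacetate carbanion 20 (not isolated)
Conditions: NaH (0.95 equiv), DMSO, rt; then 16, NaI (10 mol %), 40 °C
Reagents that add atoms: none
Why: SN2 alkylation of the diaryl phosphonoacetate carbanion under iodide catalysis; with less than one equivalent of base only the far more acidic C–H is ionised, so the free allylic alcohol needs no protection, and the new centre C12 is racemic and is erased in step 11.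

Step 11
Reactants: 21 tert-butyl (E)-2-(diphenoxyphosphoryl)-7-hydroxy-5-isopropylhept-5-enoate; 10 methyl (E)-2-(dimethoxyphosphoryl)-6-methyl-9-oxonon-5-enoate
Product: 23 tert-butyl (2Z,6E)-10-(dimethoxyphosphoryl)-2-[(E)-5-hydroxy-3-isopropylpent-3-enyl]-11-methoxy-6-methyl-11-oxoundeca-2,6-dienoate, via sodium carbanion of the alkylated diaryl phosphonate 22 (not isolated)
Conditions: NaH (1.0 equiv), THF, 0 °C; then 10, −78 to 0 °C
Reagents that add atoms: none
Why: Ando variant of the Horner–Wadsworth–Emmons reaction, in which the electron-poor diaryl phosphonate makes the addition irreversible and the elimination fast, which should place C10 cis to the ester (Z-C11=C12); the preformed carbanion of the more acidic diaryl phosphonate should add to the aldehyde at low temperature faster than the dimethyl phosphonoacetate end of 10 protonates it.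

Step 12
Reactants: 23 tert-butyl (2Z,6E)-10-(dimethoxyphosphoryl)-2-[(E)-5-hydroxy-3-isopropylpent-3-enyl]-11-methoxy-6-methyl-11-oxoundeca-2,6-dienoate
Product: 24 tert-butyl (2Z,6E)-10-(dimethoxyphosphoryl)-2-[(E)-3-isopropyl-5-oxopent-3-enyl]-11-methoxy-6-methyl-11-oxoundeca-2,6-dienoate
Conditions: MnO2, CH2Cl2, rt
Reagents that add atoms: none
Why: MnO2 oxidises only the allylic alcohol, under neutral conditions that do not ionise the phosphonoacetate.

Step 13
Reactants: 24 tert-butyl (2Z,6E)-10-(dimethoxyphosphoryl)-2-[(E)-3-isopropyl-5-oxopent-3-enyl]-11-methoxy-6-methyl-11-oxoundeca-2,6-dienoate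
Product: 25 20-tert-butyl 18-methyl (1E,3E,7E,11Z)-cembra-1,3,7,11-tetraene-18,20-dioate (achiral 14-membered carbocycle)
Conditions: LiCl, DBU, MeCN, rt, slow addition of 24 (final about 1 mM)
Reagents that add atoms: none
Why: Intramolecular Horner–Wadsworth–Emmons reaction under Masamune–Roush conditions at high dilution closes the 14-membered carbocycle; the reversible addition of the lithium-chelated dialkyl phosphonate should give the E-C3=C4 enoate (C2 trans to CO2Me), and no stereocentre remains, so 25 is achiral.

Step 14
Reactants: 25 20-tert-butyl 18-methyl (1E,3E,7E,11Z)-cembra-1,3,7,11-tetraene-18,20-dioate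
Product: 27 (7R,8S)-7-hydroxy lactone (7-O-deacetylsarcrassin D), via (7R,8R)-epoxide 26 (not isolated)
Conditions: (i) D-fructose-derived Shi ketone (0.3 equiv), Oxone (1.1 equiv KHSO5), K2CO3, Bu4NHSO4 (cat.), MeCN–CH2(OMe)2, aq. Na2B4O7/Na2EDTA buffer (pH 10.5), 0 °C; phase separation, drying, solvent switch; (ii) CSA (0.2 equiv), CH2Cl2, 0 °C
Reagents that add atoms: potassium peroxymonosulfate (active component of Oxone), [K+].[O-]S(=O)(=O)OO
Why: The dioxirane formed from the D-fructose-derived ketone and KHSO5 delivers one oxygen atom syn through a spiro transition state to the E-C7=C8 alkene (Shi epoxidation of an E-trisubstituted alkene), and the acid then lets the carbonyl oxygen of the C20 tert-butyl ester open the protonated epoxide at the tertiary carbon C8, after which the dioxacarbenium ion loses isobutene and gives back the proton. The closest known reaction types are the Shi epoxidation of the isolated alkene of a polyene that also holds conjugated esters, and the acid-induced epoxide opening by a tert-butyl ester or carbonate that ends polyepoxide cascades in a lactone or a cyclic carbonate. The only ring closed is the seven-membered lactone (O, C20, C12, C11, C10, C9, C8), by a transannular 7-exo-tet attack at the carbon that best carries positive charge, with the Z-C11=C12 bond and only two freely rotating sp3 carbons (C9, C10) holding the carbonyl oxygen near the back of the C8–O bond. C7 and C8 are set as a pair: 25 is achiral and its planar-chiral ring conformers interconvert, so the chiral ketone alone picks the alkene face and should give the (7R,8R)-epoxide, C7 keeps this C–O bond (R), and C8 is inverted by the backside attack (S), which is the anti pattern of the target. Site selectivity among four alkenes is needed and the substrate secures it, because C3=C4 and C11=C12 each carry an ester, C1=C2 is the vinylogous position of the dienoate and is shielded by the isopropyl group, and the oxidant is kept limiting. Chemoselectivity between the two ester carbonyl groups is secured by the tert-butyl group, since only the adduct of the C20 ester can collapse irreversibly, whereas addition of the C18 methyl ester is reversible.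

Step 15
Reactants: 27 (7R,8S)-7-hydroxy lactone (7-O-deacetylsarcrassin D)
Product: 28 sarcrassin D
Conditions: Ac2O, DMAP (cat.), pyridine, rt
Reagents that add atoms: acetic anhydride, CC(=O)OC(C)=O
Why: DMAP-catalysed acetylation of the only hydroxyl group; the bonds at C7 and C8 are not touched, so the (7R,8S) configuration is kept.

**Compound list**
1 | 2,3-dihydrofuran | C1CC=CO1 | starting material
2 | 2-(2-bromoethyl)-1,3-dioxolane | BrCCC1OCCO1 | starting material
3 | 5-lithio-2,3-dihydrofuran | [Li]C1=CCCO1 | intermediate
4 | 5-[2-(1,3-dioxolan-2-yl)ethyl]-2,3-dihydrofuran | C1CC=C(CCC2OCCO2)O1 | intermediate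
5 | (E)-6-(1,3-dioxolan-2-yl)-4-methylhex-3-en-1-ol | OCC/C=C(\C)CCC1OCCO1 | intermediate
6 | 2-[(E)-6-iodo-3-methylhex-3-en-1-yl]-1,3-dioxolane | ICC/C=C(\C)CCC1OCCO1 | intermediate
7 | trimethyl phosphonoacetate | COC(=O)CP(=O)(OC)OC | starting material
8 | sodium trimethyl phosphonoacetate carbanion | [Na+].COC(=O)[CH-]P(=O)(OC)OC | intermediate
9 | methyl (E)-2-(dimethoxyphosphoryl)-8-(1,3-dioxolan-2-yl)-6-methyloct-5-enoate (racemic at C4) | COC(=O)C(CC/C=C(\C)CCC1OCCO1)P(=O)(OC)OC | intermediate
10 | methyl (E)-2-(dimethoxyphosphoryl)-6-methyl-9-oxonon-5-enoate (racemic at C4) | COC(=O)C(CC/C=C(\C)CCC=O)P(=O)(OC)OC | intermediate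
11 | 4-bromobut-1-yne | C#CCCBr | starting material
12 | lithium 4-bromobut-1-ynide | [Li]C#CCCBr | intermediate
13 | methyl 5-bromopent-2-ynoate | COC(=O)C#CCCBr | intermediate
14 | alkenylcopper adduct (Cu at C2, cis to isopropyl) | COC(=O)/C([Cu])=C(/C(C)C)CCBr | intermediate
15 | methyl (E)-3-(2-bromoethyl)-4-methylpent-2-enoate | COC(=O)/C=C(/C(C)C)CCBr | intermediate
16 | (E)-3-(2-bromoethyl)-4-methylpent-2-en-1-ol | OC/C=C(/C(C)C)CCBr | intermediate
17 | diphenyl phosphite | O=[PH](Oc1ccccc1)Oc1ccccc1 | starting material
18 | tert-butyl bromoacetate | CC(C)(C)OC(=O)CBr | starting material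
19 | tert-butyl 2-(diphenoxyphosphoryl)acetate | CC(C)(C)OC(=O)CP(=O)(Oc1ccccc1)Oc1ccccc1 | intermediate
20 | sodium diphenylphosphonoacetate carbanion | [Na+].CC(C)(C)OC(=O)[CH-]P(=O)(Oc1ccccc1)Oc1ccccc1 | intermediate
21 | tert-butyl (E)-2-(diphenoxyphosphoryl)-7-hydroxy-5-isopropylhept-5-enoate (racemic at C12) | CC(C)(C)OC(=O)C(CC/C(C(C)C)=C\CO)P(=O)(Oc1ccccc1)Oc1ccccc1 | intermediate
22 | sodium carbanion of 21 | [Na+].CC(C)(C)OC(=O)[C-](CC/C(C(C)C)=C\CO)P(=O)(Oc1ccccc1)Oc1ccccc1 | intermediate
23 | tert-butyl (2Z,6E)-10-(dimethoxyphosphoryl)-2-[(E)-5-hydroxy-3-isopropylpent-3-enyl]-11-methoxy-6-methyl-11-oxoundeca-2,6-dienoate (racemic at C4) | OC/C=C(/C(C)C)CC/C(C(=O)OC(C)(C)C)=C/CC/C(C)=C/CCC(C(=O)OC)P(=O)(OC)OC | intermediate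
24 | tert-butyl (2Z,6E)-10-(dimethoxyphosphoryl)-2-[(E)-3-isopropyl-5-oxopent-3-enyl]-11-methoxy-6-methyl-11-oxoundeca-2,6-dienoate (racemic at C4) | O=C/C=C(/C(C)C)CC/C(C(=O)OC(C)(C)C)=C/CC/C(C)=C/CCC(C(=O)OC)P(=O)(OC)OC | intermediate
25 | 20-tert-butyl 18-methyl (1E,3E,7E,11Z)-cembra-1,3,7,11-tetraene-18,20-dioate (achiral) | COC(=O)/C1=C/C=C(/C(C)C)CC/C(C(=O)OC(C)(C)C)=C/CC/C(C)=C/CC1 | intermediate
26 | (7R,8R)-7,8-epoxide of 25 | COC(=O)/C1=C/C=C(/C(C)C)CC/C(C(=O)OC(C)(C)C)=C/CC[C@@]2(C)O[C@@H]2CC1 | intermediate
27 | (7R,8S)-7-hydroxy lactone (7-O-deacetylsarcrassin D) | COC(=O)/C1=C/C=C(/C(C)C)CCC2=CCC[C@](C)(OC2=O)[C@H](O)CC1 | intermediate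
28 | sarcrassin D | COC(=O)/C1=C/C=C(/C(C)C)CCC2=CCC[C@](C)(OC2=O)[C@H](OC(C)=O)CC1 | target

**Step count and risks**

Total step count: 15. Longest linear sequence: 10 (steps 1–5 and 11–15).

1. Step 14.
What may go wrong: the two alkene faces may be poorly discriminated on a flexible ring, or oxygen transfer to C1=C2 may compete. After activation of the epoxide, loss of a proton from C19 or C9, or a hydride shift from C7, may outrun the transannular attack.
Fallback (sets out from 24, comes back at 28): the order of the rings is reversed. The same two-stage operation would be run on the open-chain enal 24. There C7=C8 is again the only unconjugated alkene, and free rotation lets the ester carbonyl reach the back of C8. Shi epoxidation would give the (7R,8R)-epoxy enal F1. CSA would convert it into the open-chain hydroxy lactone F2. Acetylation (Ac2O, DMAP, pyridine) would give the open-chain acetoxy lactone F3. LiCl and DBU at high dilution would then close C3=C4 last and give 28 directly.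

2. Step 13.
What may go wrong: intermolecular olefination may lead to oligomers, γ-deprotonation of the enal may erode the C1=C2 geometry, or E control at C3=C4 may be incomplete.
Fallback (sets out from 16, 9 and 19, comes back at 25): C3=C4 is made between two molecules and the ring closure is moved to C11=C12. MnO2 would turn 16 into (E)-3-(2-bromoethyl)-4-methylpent-2-enal F4. Phosphonate 9, deprotonated with NaH in THF, would olefinate F4 to the bromo dienoate acetal F5. Carbanion 20 would displace the bromide to give the diaryl phosphonate acetal F6. Dilute aqueous acid would free the diaryl phosphonate aldehyde F7. NaH in THF at high dilution would then close the ring by an intramolecular Z-selective HWE reaction and give 25.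

3. Step 11.
What may go wrong: proton transfer from the dimethyl phosphonoacetate end of 10 to carbanion 22 may be followed by self-condensation of 10, and Z control may be eroded.
Fallback (sets out from 6, comes back at 23): the acidic phosphonoacetate is installed only after the olefination. Dilute aqueous acid would convert 6 into (E)-7-iodo-4-methylhept-4-enal F8. Carbanion 22 would olefinate F8 to the iodo dienoate F9. Carbanion 8 would then displace the iodide to give 23.

**Further compounds**
F1 | step 14 | (7R,8R)-7,8-epoxide of enal 24 | O=C/C=C(/C(C)C)CC/C(C(=O)OC(C)(C)C)=C/CC[C@@]1(C)O[C@@H]1CCC(C(=O)OC)P(=O)(OC)OC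
F2 | step 14 | open-chain (7R,8S)-hydroxy lactone bearing the enal and the dimethyl phosphonoacetate ends | O=C/C=C(/C(C)C)CCC1=CCC[C@](C)(OC1=O)[C@H](O)CCC(C(=O)OC)P(=O)(OC)OC
F3 | step 14 | open-chain (7R,8S)-acetoxy lactone bearing the enal and the dimethyl phosphonoacetate ends | O=C/C=C(/C(C)C)CCC1=CCC[C@](C)(OC1=O)[C@H](OC(C)=O)CCC(C(=O)OC)P(=O)(OC)OC
F4 | step 13 | (E)-3-(2-bromoethyl)-4-methylpent-2-enal | O=C/C=C(/C(C)C)CCBr
F5 | step 13 | methyl (2E,4E)-7-bromo-2-[(E)-6-(1,3-dioxolan-2-yl)-4-methylhex-3-enyl]-5-isopropylhepta-2,4-dienoate | COC(=O)/C(CC/C=C(\C)CCC1OCCO1)=C/C=C(/C(C)C)CCBr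
F6 | step 13 | 1-tert-butyl 9-methyl (5E,7E)-2-(diphenoxyphosphoryl)-8-[(E)-6-(1,3-dioxolan-2-yl)-4-methylhex-3-enyl]-5-isopropylnona-5,7-dienedioate | COC(=O)/C(CC/C=C(\C)CCC1OCCO1)=C/C=C(/C(C)C)CCC(C(=O)OC(C)(C)C)P(=O)(Oc1ccccc1)Oc1ccccc1
F7 | step 13 | 1-tert-butyl 9-methyl (5E,7E)-2-(diphenoxyphosphoryl)-5-isopropyl-8-[(E)-4-methyl-7-oxohept-3-enyl]nona-5,7-dienedioate | COC(=O)/C(CC/C=C(\C)CCC=O)=C/C=C(/C(C)C)CCC(C(=O)OC(C)(C)C)P(=O)(Oc1ccccc1)Oc1ccccc1
F8 | step 11 | (E)-7-iodo-4-methylhept-4-enal | ICC/C=C(\C)CCC=O
F9 | step 11 | tert-butyl (2Z,6E)-2-[(E)-5-hydroxy-3-isopropylpent-3-enyl]-9-iodo-6-methylnona-2,6-dienoate | OC/C=C(/C(C)C)CC/C(C(=O)OC(C)(C)C)=C/CC/C(C)=C/CCI
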